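The pentamer is cut at the ring C–O–ring D ether into an ABC unit and a DE bromide, and ring B of the ABC unit is grown, not coupled. The feature exploited is ring B itself: O-aryl at C1 (ring A) para to O-aryl at C4 (ring C), with oxygen on C3 and C5 beside C4. A thermal cyclobutenone–ynol ether benzannulation forms C1–C2 and C5–C6, recloses C4–C5 and aromatises, so both crowded ether oxygens arrive already bonded to their future ring B carbons. Its precursors are a racemic 3-ethoxy-4-aryloxycyclobutenone bearing protected ring C and the ethynyl ether of 2,4,6-trimethoxyphenol (ring A).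

Key step: step 9

Remark: the target is achiral; the only stereocentres on the way (C4 of 12, the sp3 carbons of 21 and 23) are racemic and vanish on aromatisation. Compounds 13, 27 and 28 are taken as purchasable.

Step 1
Reactants: 1 2-hydroxy-4,6-dimethoxybenzaldehyde
Product: 2 4,6-dimethoxy-2-(methoxymethoxy)benzaldehyde
Conditions: MOMCl, iPr2NEt, CH2Cl2, 0 °C → rt
Reagents that add atoms: chloromethyl methyl ether (MOMCl), COCCl
Why: O-alkylation of the only phenol with an alkoxymethyl chloride (MOM protection) masks the future ring B-bearing oxygen with a group that is inert to peracid and base and is later removable without touching a benzyl ether.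

Step 2
Reactants: 2 4,6-dimethoxy-2-(methoxymethoxy)benzaldehyde
Product: 4 2,4-dimethoxy-6-(methoxymethoxy)phenol, via aryl formate 3 (not isolated)
Conditions: mCPBA, CH2Cl2, 0 °C → rt; aq. NaHCO3 wash; then K2CO3 (cat.), MeOH, rt
Reagents that add atoms: mCPBA, OOC(=O)c1cccc(Cl)c1
Why: Baeyer–Villiger oxidation, in which the electron-rich trioxygenated aryl group migrates in preference to hydride, gives aryl formate 3, and mild base-catalysed methanolysis should then unveil the phenol at the former formyl carbon.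

Step 3
Reactants: 4 2,4-dimethoxy-6-(methoxymethoxy)phenol
Product: 5 2-(benzyloxy)-1,5-dimethoxy-3-(methoxymethoxy)benzene
Conditions: BnBr, K2CO3, DMF, rt → 50 °C
Reagents that add atoms: benzyl bromide, BrCc1ccccc1
Why: Williamson ether synthesis on the single free phenol installs the benzyl group on the oxygen that will later carry ring D.

Step 4
Reactants: 5 2-(benzyloxy)-1,5-dimethoxy-3-(methoxymethoxy)benzene
Product: 6 2-(benzyloxy)-3,5-dimethoxyphenol
Conditions: conc. HCl (cat.), MeOH, 50 °C
Reagents that add atoms: none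
Why: Acid-catalysed acetal exchange with methanol removes only the MOM group, since benzyl and methyl aryl ethers are stable to dilute acid.

Step 5
Reactants: 6 2-(benzyloxy)-3,5-dimethoxyphenol; 7 bromoacetic acid
Product: 8 2-[2-(benzyloxy)-3,5-dimethoxyphenoxy]acetic acid
Conditions: NaOH, H2O, reflux; then aq. HCl
Reagents that add atoms: none
Why: Williamson etherification of the phenoxide with bromoacetate (SN2 at a primary carbon) is the classical preparation of aryloxyacetic acids and puts the ring C oxygen on an sp3 carbon.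

Step 6
Reactants: 8 2-[2-(benzyloxy)-3,5-dimethoxyphenoxy]acetic acid; 9 ethoxyacetylene
Product: 12 rac-4-[2-(benzyloxy)-3,5-dimethoxyphenoxy]-3-ethoxycyclobut-2-en-1-one, via acid chloride 10 (not isolated), via aryloxyketene 11 (not isolated)
Conditions: (COCl)2, DMF (cat.), CH2Cl2, 0 °C → rt, evaporate; then 9 (3 equiv), Et3N, Et2O, 0 °C → rt, slow addition of 10
Reagents that add atoms: none
Why: Et3N dehydrochlorinates 10 to ketene 11, which undergoes thermal [2+2] ketene–alkyne cycloaddition with the ynol ether, the unsubstituted alkyne carbon bonding to the ketene carbonyl carbon so that ethoxy sits at C3 and aryloxy at C4; the C4 stereocentre forms uncontrolled as the racemate, which suffices.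

Step 7
Reactants: 13 2,4,6-trimethoxyphenol; 14 trichloroethylene
Product: 16 2-{[(E)-1,2-dichloroethenyl]oxy}-1,3,5-trimethoxybenzene, via dichloroacetylene 15 (not isolated)
Conditions: K2CO3, DMF, 70 °C
Reagents that add atoms: none
Why: Nucleophilic vinylation: base dehydrochlorinates trichloroethylene to 15, the 2,6-disubstituted phenoxide adds to its unhindered sp carbon, and anti protonation should give the (E)-dichlorovinyl ether.

Step 8
Reactants: 16 2-{[(E)-1,2-dichloroethenyl]oxy}-1,3,5-trimethoxybenzene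
Product: 19 2-(ethynyloxy)-1,3,5-trimethoxybenzene, via chloroethynyl ether 17 (not isolated), via lithium acetylide 18 (not isolated)
Conditions: n-BuLi (2.2 equiv), Et2O, −78 → −40 °C; then H2O–THF, −78 → 0 °C; used at once as a cold solution
Reagents that add atoms: none
Why: Ynol ether synthesis from a 1,2-dichlorovinyl ether: deprotonation and loss of LiCl give 17, chlorine–lithium exchange gives 18, and protonation gives the terminal ynol ether, the same quench undoing any aryl ring lithiation.

Step 9
Reactants: 12 rac-4-[2-(benzyloxy)-3,5-dimethoxyphenoxy]-3-ethoxycyclobut-2-en-1-one; 19 2-(ethynyloxy)-1,3,5-trimethoxybenzene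
Product: 24 2-[2-(benzyloxy)-3,5-dimethoxyphenoxy]-3-ethoxy-5-(2,4,6-trimethoxyphenoxy)phenol, via vinylketene 20 (not isolated), via vinylcyclobutenone 21 (not isolated), via dienylketene 22 (not isolated), via cyclohexadienone 23 (not isolated)
Conditions: 19 (2 equiv), toluene, 80 → 110 °C, Ar; then K2CO3 (cat.), MeOH, rt
Reagents that add atoms: none
Why: Heat opens 12 by conrotatory four-electron cleavage of its C1–C4 bond (aryloxy turning outward) to vinylketene 20, whose ketene C=C adds ynol ether 19 by [2+2] cycloaddition to give vinylcyclobutenone 21, and a second four-electron opening gives dienylketene 22. Ring B then closes by thermal disrotatory six-electron electrocyclisation of 22, the ketene carbon (future C5) bonding to the aryloxy-bearing terminus (future C4), and enolisation of cyclohexadienone 23 aromatises the ring. The closest known reaction type is the Danheiser benzannulation of cyclobutenones with alkoxy- and siloxyacetylenes; an aryl ethynyl ether is a less usual member of the same class, and it cannot lose ketene by retro-ene fragmentation because it has no beta hydrogen. No stereocentre remains to be controlled, since the racemic C4 of 12 and the sp3 carbons of 21 and 23 all end as aromatic carbons. The one selectivity required is the orientation of the [2+2] step, and the polarisation of 19 secures it: its electron-rich unsubstituted carbon attacks the electrophilic ketene carbonyl carbon, so the 2,4,6-trimethoxyphenoxy group ends at C1, across the ring from the ring C ether at C4 and two carbons from the new C5 hydroxyl. The closing carbonate–methanol treatment should return any 24 that a ketene has O-acylated, and since each ether oxygen came in on a non-aromatic carbon, no crowded phenol has to be arylated at ring B.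

Step 10
Reactants: 24 2-[2-(benzyloxy)-3,5-dimethoxyphenoxy]-3-ethoxy-5-(2,4,6-trimethoxyphenoxy)phenol
Product: 25 2-{4-[2-(benzyloxy)-3,5-dimethoxyphenoxy]-3-ethoxy-5-methoxyphenoxy}-1,3,5-trimethoxybenzene
Conditions: MeI, K2CO3, acetone, reflux
Reagents that add atoms: iodomethane, CI
Why: Williamson methylation caps the ring B hydroxyl so that the later copper coupling meets only one phenol.

Step 11
Reactants: 25 2-{4-[2-(benzyloxy)-3,5-dimethoxyphenoxy]-3-ethoxy-5-methoxyphenoxy}-1,3,5-trimethoxybenzene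
Product: 26 2-[2-ethoxy-6-methoxy-4-(2,4,6-trimethoxyphenoxy)phenoxy]-4,6-dimethoxyphenol
Conditions: H2 (1 atm), Pd/C (10 wt %), EtOAc–MeOH, rt
Reagents that add atoms: none
Why: Catalytic hydrogenolysis cleaves only the benzylic C–O bond, leaving alkyl aryl and diaryl ethers intact, and frees the ring C hydroxyl that must carry ring D.

Step 12
Reactants: 27 4-bromo-2,6-dimethoxyphenol; 28 (3,4,5-trimethoxyphenyl)boronic acid
Product: 29 5-bromo-1,3-dimethoxy-2-(3,4,5-trimethoxyphenoxy)benzene
Conditions: Cu(OAc)2 (0.3 equiv), pyridine, 4 Å MS, CH2Cl2, O2 (1 atm), rt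
Reagents that add atoms: none
Why: Chan–Lam coupling (aryl transfer from boron to divalent copper, then C–O reductive elimination) arylates hindered phenols at room temperature and leaves the C–Br bond untouched.

Step 13
Reactants: 26 2-[2-ethoxy-6-methoxy-4-(2,4,6-trimethoxyphenoxy)phenoxy]-4,6-dimethoxyphenol; 29 5-bromo-1,3-dimethoxy-2-(3,4,5-trimethoxyphenoxy)benzene
Product: 30 fully O-alkylated pentamer (rings A, C, D and E per-O-methylated; ring B 3-ethoxy-5-methoxy)
Conditions: CuI (10 mol %), picolinic acid (20 mol %), K3PO4, DMSO, 100 °C, Ar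
Reagents that add atoms: none
Why: Ullmann-type diaryl ether synthesis with the CuI–picolinic acid system, which is established for 2,6-disubstituted phenols; the crowding lies on the nucleophile, while the C–Br carbon of 29 has hydrogen at both ortho positions.

Step 14
Reactants: 30 fully O-alkylated pentamer
Product: 31 2-{4-[2-[3,5-dihydroxy-4-(3,4,5-trihydroxyphenoxy)phenoxy]-3,5-dihydroxyphenoxy]-3,5-dihydroxyphenoxy}benzene-1,3,5-triol (target)
Conditions: BBr3 (excess), CH2Cl2, −78 °C → rt, Ar; then H2O, 0 °C; isolation under Ar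
Reagents that add atoms: none
Why: Lewis-acid ether cleavage: BBr3 complexes each alkyl aryl ether oxygen and bromide removes methyl or ethyl by SN2, whereas the four diaryl ether oxygens carry no sp3 carbon and should survive, so aqueous work-up releases all twelve hydroxyls.

Compound list
1 | 2-hydroxy-4,6-dimethoxybenzaldehyde | COc1cc(O)c(C=O)c(OC)c1 | starting material
2 | 4,6-dimethoxy-2-(methoxymethoxy)benzaldehyde | COCOc1cc(OC)cc(OC)c1C=O | intermediate
3 | 2,4-dimethoxy-6-(methoxymethoxy)phenyl formate (not isolated) | COCOc1cc(OC)cc(OC)c1OC=O | intermediate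
4 | 2,4-dimethoxy-6-(methoxymethoxy)phenol | COCOc1cc(OC)cc(OC)c1O | intermediate
5 | 2-(benzyloxy)-1,5-dimethoxy-3-(methoxymethoxy)benzene | COCOc1cc(OC)cc(OC)c1OCc1ccccc1 | intermediate
6 | 2-(benzyloxy)-3,5-dimethoxyphenol | Oc1cc(OC)cc(OC)c1OCc1ccccc1 | intermediate
7 | bromoacetic acid | OC(=O)CBr | starting material
8 | 2-[2-(benzyloxy)-3,5-dimethoxyphenoxy]acetic acid | OC(=O)COc1cc(OC)cc(OC)c1OCc1ccccc1 | intermediate
9 | ethoxyacetylene | CCOC#C | starting material
10 | 2-[2-(benzyloxy)-3,5-dimethoxyphenoxy]acetyl chloride (not isolated) | ClC(=O)COc1cc(OC)cc(OC)c1OCc1ccccc1 | intermediate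
11 | [2-(benzyloxy)-3,5-dimethoxyphenoxy]ketene (not isolated) | O=C=COc1cc(OC)cc(OC)c1OCc1ccccc1 | intermediate
12 | rac-4-[2-(benzyloxy)-3,5-dimethoxyphenoxy]-3-ethoxycyclobut-2-en-1-one | CCOC1=CC(=O)C1Oc1cc(OC)cc(OC)c1OCc1ccccc1 | intermediate
13 | 2,4,6-trimethoxyphenol | COc1cc(OC)c(O)c(OC)c1 | starting material
14 | trichloroethylene | ClC=C(Cl)Cl | starting material
15 | dichloroacetylene (not isolated) | ClC#CCl | intermediate
16 | 2-{[(E)-1,2-dichloroethenyl]oxy}-1,3,5-trimethoxybenzene | Cl/C=C(Cl)\Oc1c(OC)cc(OC)cc1OC | intermediate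
17 | 2-[(chloroethynyl)oxy]-1,3,5-trimethoxybenzene (not isolated) | ClC#COc1c(OC)cc(OC)cc1OC | intermediate
18 | lithium (2,4,6-trimethoxyphenoxy)acetylide (not isolated) | [Li]C#COc1c(OC)cc(OC)cc1OC | intermediate
19 | 2-(ethynyloxy)-1,3,5-trimethoxybenzene | C#COc1c(OC)cc(OC)cc1OC | intermediate
20 | (3Z)-4-[2-(benzyloxy)-3,5-dimethoxyphenoxy]-3-ethoxybuta-1,3-dien-1-one (not isolated) | O=C=C/C(OCC)=C/Oc1cc(OC)cc(OC)c1OCc1ccccc1 | intermediate
21 | rac-4-{(Z)-2-[2-(benzyloxy)-3,5-dimethoxyphenoxy]-1-ethoxyethenyl}-3-(2,4,6-trimethoxyphenoxy)cyclobut-2-en-1-one (not isolated) | O=C1C=C(Oc2c(OC)cc(OC)cc2OC)C1/C(OCC)=C/Oc1cc(OC)cc(OC)c1OCc1ccccc1 | intermediate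
22 | (3E,5Z)-6-[2-(benzyloxy)-3,5-dimethoxyphenoxy]-5-ethoxy-3-(2,4,6-trimethoxyphenoxy)hexa-1,3,5-trien-1-one (not isolated) | O=C=C/C(Oc1c(OC)cc(OC)cc1OC)=C\C(OCC)=C\Oc1cc(OC)cc(OC)c1OCc1ccccc1 | intermediate
23 | rac-6-[2-(benzyloxy)-3,5-dimethoxyphenoxy]-5-ethoxy-3-(2,4,6-trimethoxyphenoxy)cyclohexa-2,4-dien-1-one (not isolated) | O=C1C=C(Oc2c(OC)cc(OC)cc2OC)C=C(OCC)C1Oc1cc(OC)cc(OC)c1OCc1ccccc1 | intermediate
24 | 2-[2-(benzyloxy)-3,5-dimethoxyphenoxy]-3-ethoxy-5-(2,4,6-trimethoxyphenoxy)phenol | CCOc1cc(Oc2c(OC)cc(OC)cc2OC)cc(O)c1Oc1cc(OC)cc(OC)c1OCc1ccccc1 | intermediate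
25 | 2-{4-[2-(benzyloxy)-3,5-dimethoxyphenoxy]-3-ethoxy-5-methoxyphenoxy}-1,3,5-trimethoxybenzene | CCOc1cc(Oc2c(OC)cc(OC)cc2OC)cc(OC)c1Oc1cc(OC)cc(OC)c1OCc1ccccc1 | intermediate
26 | 2-[2-ethoxy-6-methoxy-4-(2,4,6-trimethoxyphenoxy)phenoxy]-4,6-dimethoxyphenol | CCOc1cc(Oc2c(OC)cc(OC)cc2OC)cc(OC)c1Oc1cc(OC)cc(OC)c1O | intermediate
27 | 4-bromo-2,6-dimethoxyphenol | COc1cc(Br)cc(OC)c1O | starting material
28 | (3,4,5-trimethoxyphenyl)boronic acid | COc1cc(B(O)O)cc(OC)c1OC | starting material
29 | 5-bromo-1,3-dimethoxy-2-(3,4,5-trimethoxyphenoxy)benzene | COc1cc(Br)cc(OC)c1Oc1cc(OC)c(OC)c(OC)c1 | intermediate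
30 | fully O-alkylated pentamer (eleven methyl ethers, one ethyl ether on ring B C3) | COc1cc(OC)c(Oc2cc(OCC)c(Oc3cc(OC)cc(OC)c3Oc3cc(OC)c(Oc4cc(OC)c(OC)c(OC)c4)c(OC)c3)c(OC)c2)c(OC)c1 | intermediate
31 | 2-{4-[2-[3,5-dihydroxy-4-(3,4,5-trihydroxyphenoxy)phenoxy]-3,5-dihydroxyphenoxy]-3,5-dihydroxyphenoxy}benzene-1,3,5-triol | Oc1cc(O)c(Oc2cc(O)c(Oc3cc(O)cc(O)c3Oc3cc(O)c(Oc4cc(O)c(O)c(O)c4)c(O)c3)c(O)c2)c(O)c1 | target

Total step count: 14.
Longest linear sequence: 11 steps (steps 1–6, 9, 10, 11, 13, 14, from aldehyde 1).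

Steps most likely to fail

Step 9. The vinylketene may dimerise, or be consumed by the product phenol, faster than the only moderately nucleophilic aryl ynol ether traps it, and the ynol ether may polymerise on heating. The fallback sets out from 13 and 27 and comes back to the route at 31. It takes ring B ready-made and forms both of its ether bonds by copper-catalysed C–O coupling, each time with the hindered partner as the phenol. Benzylation of 27 (BnBr, K2CO3, DMF) gives 2-(benzyloxy)-5-bromo-1,3-dimethoxybenzene F1. Coupling of F1 with 13 (CuI, picolinic acid, K3PO4, DMSO, 100 °C) should give 2-[4-(benzyloxy)-3,5-dimethoxyphenoxy]-1,3,5-trimethoxybenzene F2, and hydrogenolysis (H2, Pd/C) gives 2,6-dimethoxy-4-(2,4,6-trimethoxyphenoxy)phenol F3. F3 is coupled under the same CuI conditions with commercial 2-bromo-4,6-dimethoxybenzaldehyde (COc1cc(Br)c(C=O)c(OC)c1), whose ortho formyl group activates the bromide, to give 2-[2,6-dimethoxy-4-(2,4,6-trimethoxyphenoxy)phenoxy]-4,6-dimethoxybenzaldehyde F4. Baeyer–Villiger oxidation (mCPBA, CH2Cl2) gives 2-[2,6-dimethoxy-4-(2,4,6-trimethoxyphenoxy)phenoxy]-4,6-dimethoxyphenyl formate F5, and methanolysis (K2CO3, MeOH) gives 2-[2,6-dimethoxy-4-(2,4,6-trimethoxyphenoxy)phenoxy]-4,6-dimethoxyphenol F6, the ring B methoxy analogue of 26. Coupling of F6 with 29 as in step 13 should give the dodecamethyl ether of 31 F7, and BBr3 as in step 14 leads to 31.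

Step 13. Oxidative addition of the electron-rich bromide and C–O bond formation from the crowded phenoxide may both be slow, so that hydrodebromination and catalyst decay outrun the coupling. The fallback sets out from 29 and 26 and comes back to the route at 30. It turns the aryl partner from a halide into a boron reagent. Bromine–lithium exchange on 29 (n-BuLi, THF, −78 °C) gives [3,5-dimethoxy-4-(3,4,5-trimethoxyphenoxy)phenyl]lithium F8, which is trapped with B(OiPr)3 and hydrolysed with aqueous HCl to [3,5-dimethoxy-4-(3,4,5-trimethoxyphenoxy)phenyl]boronic acid F9. Chan–Lam coupling of F9 with 26 (Cu(OAc)2, pyridine, 4 Å MS, CH2Cl2, air, rt) should then give 30 at room temperature without an oxidative addition step.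

Step 14. Cleavage may stop at partly alkylated congeners, and the free dodecaphenol may oxidise in air or be lost on polar stationary phases during isolation. The fallback sets out from 30 and comes back to the route at 31. The polyphenol is carried through a stable derivative instead of being isolated from the BBr3 reaction. The crude product of the BBr3 treatment is acetylated at once (Ac2O, pyridine, rt) to the dodecaacetate of 31 F10, which can be purified on silica gel, where under-dealkylated material is separated for resubmission. Zemplén transesterification (NaOMe cat., degassed MeOH, 0 °C, Ar, then acidic ion-exchange resin) should then release 31 under non-oxidising conditions.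

Further compounds
F1 | step 9 | 2-(benzyloxy)-5-bromo-1,3-dimethoxybenzene | COc1cc(Br)cc(OC)c1OCc1ccccc1
F2 | step 9 | 2-[4-(benzyloxy)-3,5-dimethoxyphenoxy]-1,3,5-trimethoxybenzene | COc1cc(OC)c(Oc2cc(OC)c(OCc3ccccc3)c(OC)c2)c(OC)c1
F3 | step 9 | 2,6-dimethoxy-4-(2,4,6-trimethoxyphenoxy)phenol | COc1cc(OC)c(Oc2cc(OC)c(O)c(OC)c2)c(OC)c1
F4 | step 9 | 2-[2,6-dimethoxy-4-(2,4,6-trimethoxyphenoxy)phenoxy]-4,6-dimethoxybenzaldehyde | COc1cc(OC)c(Oc2cc(OC)c(Oc3cc(OC)cc(OC)c3C=O)c(OC)c2)c(OC)c1
F5 | step 9 | 2-[2,6-dimethoxy-4-(2,4,6-trimethoxyphenoxy)phenoxy]-4,6-dimethoxyphenyl formate | COc1cc(OC)c(Oc2cc(OC)c(Oc3cc(OC)cc(OC)c3OC=O)c(OC)c2)c(OC)c1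
F6 | step 9 | 2-[2,6-dimethoxy-4-(2,4,6-trimethoxyphenoxy)phenoxy]-4,6-dimethoxyphenol | COc1cc(OC)c(Oc2cc(OC)c(Oc3cc(OC)cc(OC)c3O)c(OC)c2)c(OC)c1
F7 | step 9 | dodecamethyl ether of 31 | COc1cc(OC)c(Oc2cc(OC)c(Oc3cc(OC)cc(OC)c3Oc3cc(OC)c(Oc4cc(OC)c(OC)c(OC)c4)c(OC)c3)c(OC)c2)c(OC)c1
F8 | step 13 | [3,5-dimethoxy-4-(3,4,5-trimethoxyphenoxy)phenyl]lithium | [Li]c1cc(OC)c(Oc2cc(OC)c(OC)c(OC)c2)c(OC)c1
F9 | step 13 | [3,5-dimethoxy-4-(3,4,5-trimethoxyphenoxy)phenyl]boronic acid | OB(O)c1cc(OC)c(Oc2cc(OC)c(OC)c(OC)c2)c(OC)c1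
F10 | step 14 | dodecaacetate of 31 | CC(=O)Oc1cc(OC(C)=O)c(Oc2cc(OC(C)=O)c(Oc3cc(OC(C)=O)cc(OC(C)=O)c3Oc3cc(OC(C)=O)c(Oc4cc(OC(C)=O)c(OC(C)=O)c(OC(C)=O)c4)c(OC(C)=O)c3)c(OC(C)=O)c2)c(OC(C)=O)c1
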